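Ring C is cut at O1–C2 and C3–C4. C4 is a ketone and C2 is the O1-bearing benzylic carbon, so C3 is the central carbon of a masked 1,3-dicarbonyl. The C2–C3 unit is therefore delivered as a benzoyl carbene (a sulfoxonium ylide) to a salicylaldehyde that already carries ring A, the piperidine and one free phenol, the future O1. Phenol-directed rhodium insertion into the aldehyde C–H, carbene insertion (C3–C4) and cyclodehydration (O1–C2) give the flavone in one operation. The (2R)-piperidine centre comes from a sulfinyl imine addition, and C2 is set (S) afterwards by conjugate reduction with a ligated CuH.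

Key step: step 7

Remark: 1, 4 and 14 are taken as purchasable (otherwise each is one known step from 5-chloropentan-1-ol, from phloroglucinol, or from benzoyl chloride and trimethylsulfoxonium iodide), and in step 8 the ligand antipode written is assumed to be the one that gives (2S); if a test on a model flavone shows the opposite sense, its mirror image is used.

Step 1
Reactants: 1 5-chloropentanal; 2 (R)-2-methylpropane-2-sulfinamide
Product: 3 (R)-N-[(1E)-5-chloropentylidene]-2-methylpropane-2-sulfinamide
Conditions: Ti(OEt)4, THF, rt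
Reagents that add atoms: none
Why: Ellman condensation of an aldehyde with tert-butanesulfinamide; Ti(OEt)4 activates the carbonyl and binds the water, and the sulfur stereocentre is not involved.

Step 2
Reactants: 4 3,5-bis(benzyloxy)phenol
Product: 5 [3,5-bis(benzyloxy)phenoxy]tri(propan-2-yl)silane
Conditions: NaH, THF, 0 °C; then TIPSCl, rt
Reagents that add atoms: chlorotri(propan-2-yl)silane (TIPSCl), CC(C)[Si](Cl)(C(C)C)C(C)C
Why: Williamson-type O-silylation of the sodium phenoxide; the bulky TIPS ether marks the one oxygen that will become O1 and, as a poor ligand for lithium, leaves the carbon between the two benzyloxy groups as the site of the next metalation.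

Step 3
Reactants: 5 [3,5-bis(benzyloxy)phenoxy]tri(propan-2-yl)silane; 3 (R)-N-[(1E)-5-chloropentylidene]-2-methylpropane-2-sulfinamide
Product: 9 (2R)-2-{2,6-bis(benzyloxy)-4-[tri(propan-2-yl)silyloxy]phenyl}-1-[(R)-tert-butylsulfinyl]piperidine, via aryllithium 6 (not isolated), via arylmagnesium bromide 7 (not isolated), via chloro sulfinamide 8 (not isolated)
Conditions: n-BuLi, Et2O, 0 °C → rt; MgBr2·OEt2, 0 °C; 3, CH2Cl2, −48 °C → 0 °C; then KOt-Bu, THF, rt
Reagents that add atoms: none
Why: Directed ortho-metalation removes the proton flanked by the two benzyloxy groups, and after exchange to magnesium the aryl group adds to the (R)-sulfinyl aldimine through the six-membered chelate of the Ellman addition (sulfinyl oxygen on magnesium, tert-butyl equatorial) on the Si face, which sets the (R) carbon; the potassium sulfinamide then closes the piperidine by 6-exo-tet displacement of chloride.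

Step 4
Reactants: 9 (2R)-2-{2,6-bis(benzyloxy)-4-[tri(propan-2-yl)silyloxy]phenyl}-1-[(R)-tert-butylsulfinyl]piperidine
Product: 11 (2R)-2-{2,6-bis(benzyloxy)-4-[tri(propan-2-yl)silyloxy]phenyl}-1-methylpiperidine, via secondary piperidine 10 (not isolated)
Conditions: HCl (4 M in dioxane), MeOH, 0 °C → rt; evaporate; then NaOAc, 37% aq. CH2O, NaBH(OAc)3, ClCH2CH2Cl, rt
Reagents that add atoms: formaldehyde, C=O
Why: Acid methanolysis cleaves the N–S bond and the secondary amine is then methylated by reductive amination with formaldehyde and NaBH(OAc)3, neither event touching the benzylic stereocentre.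

Step 5
Reactants: 11 (2R)-2-{2,6-bis(benzyloxy)-4-[tri(propan-2-yl)silyloxy]phenyl}-1-methylpiperidine
Product: 12 3,5-bis(benzyloxy)-4-[(2R)-1-methylpiperidin-2-yl]phenol
Conditions: Bu4NF, THF, 0 °C → rt
Reagents that add atoms: none
Why: Fluoride-induced cleavage of the Si–O bond (silyl ether deprotection) frees only the phenol para to the piperidine-bearing carbon, the benzyl ethers being inert.

Step 6
Reactants: 12 3,5-bis(benzyloxy)-4-[(2R)-1-methylpiperidin-2-yl]phenol
Product: 13 2,4-bis(benzyloxy)-6-hydroxy-3-[(2R)-1-methylpiperidin-2-yl]benzaldehyde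
Conditions: MgCl2, Et3N, (CH2O)n, MeCN, reflux
Reagents that add atoms: paraformaldehyde (as formaldehyde), C=O
Why: Magnesium phenoxide-directed ortho-formylation (Casnati–Skattebøl reaction): formaldehyde is delivered within the magnesium chelate to the carbon next to the phenol and a second formaldehyde oxidises the benzylic alkoxide, and since both ortho carbons are equivalent a single aldehyde should result.

Step 7
Reactants: 13 2,4-bis(benzyloxy)-6-hydroxy-3-[(2R)-1-methylpiperidin-2-yl]benzaldehyde; 14 2-[dimethyl(oxo)-λ6-sulfanylidene]-1-phenylethan-1-one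
Product: 16 5,7-bis(benzyloxy)-6-[(2R)-1-methylpiperidin-2-yl]-2-phenyl-4H-chromen-4-one, via 1,3-diketone 15 (not isolated)
Conditions: [Cp*RhCl2]2 (Cp* = pentamethylcyclopentadienyl, 4 mol %), AgSbF6 (16 mol %), PivOH (2 equiv), ClCH2CH2Cl, 80 °C
Reagents that add atoms: none
Why: The phenoxide of 13 binds the Cp*Rh fragment and directs cleavage of the aldehyde C–H to a five-membered acyl rhodacycle; ylide 14 coordinates and loses dimethyl sulfoxide to give a rhodium carbene, migratory insertion of the acyl group makes C3–C4, and protodemetalation releases diketone 15 and returns trivalent rhodium without an external oxidant. Under the acid present, the one free phenol adds to the benzoyl carbonyl (6-exo-trig, then loss of water, driven by formation of the aromatic 4-pyranone) and closes ring C through O1–C2. This is the known rhodium-catalysed annulation of salicylaldehydes with sulfoxonium ylides to chromones. No stereocentre is formed, and the (2R)-piperidine centre is not touched because pivalic acid keeps the amine protonated and off the metal. The step needs carbene insertion into the acyl–rhodium bond to win over insertion into the phenol O–H, which the chelated acyl rhodacycle favours, and it needs closure through the right oxygen, which is secured because the oxygen next to the piperidine-bearing carbon is benzylated, so only the oxygen next to C8–H can become O1 and the 6-substituted flavone should form.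

Step 8
Reactants: 16 5,7-bis(benzyloxy)-6-[(2R)-1-methylpiperidin-2-yl]-2-phenyl-4H-chromen-4-one
Product: 18 (2S)-5,7-bis(benzyloxy)-6-[(2R)-1-methylpiperidin-2-yl]-2-phenyl-2,3-dihydro-4H-chromen-4-one, via silyl enol ether 17 (not isolated)
Conditions: Cu(OAc)2 (5 mol %), (S)-DTBM-SEGPHOS (5.5 mol %), (EtO)2MeSiH, toluene, 0 °C → rt; then 1 M aq. HCl, THF, 0 °C
Reagents that add atoms: none
Why: Asymmetric conjugate reduction with a bisphosphine-ligated CuH: hydride is delivered to C2 of the chromone on the face selected by the chiral ligand, which sets (2S), the copper enolate is silylated to close the cycle, and the enol ether is hydrolysed only on work-up so the ketone is never exposed to the hydride.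

Step 9
Reactants: 18 (2S)-5,7-bis(benzyloxy)-6-[(2R)-1-methylpiperidin-2-yl]-2-phenyl-2,3-dihydro-4H-chromen-4-one
Product: 19 (2S)-5,7-dihydroxy-6-[(2R)-1-methylpiperidin-2-yl]-2-phenyl-2,3-dihydro-4H-chromen-4-one
Conditions: H2 (1 atm), 10% Pd/C, EtOAc/MeOH, rt
Reagents that add atoms: none
Why: Hydrogenolysis of the two aryl benzyl ethers on palladium under neutral conditions should be faster than cleavage of the cyclic C2–O1 and C–N benzylic bonds and leaves both stereocentres untouched.

Compound list
1 | 5-chloropentanal | O=CCCCCCl | starting material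
2 | (R)-2-methylpropane-2-sulfinamide | CC(C)(C)[S@@](=O)N | starting material
3 | (R)-N-[(1E)-5-chloropentylidene]-2-methylpropane-2-sulfinamide | CC(C)(C)[S@@](=O)/N=C/CCCCCl | intermediate
4 | 3,5-bis(benzyloxy)phenol | Oc1cc(OCc2ccccc2)cc(OCc2ccccc2)c1 | starting material
5 | [3,5-bis(benzyloxy)phenoxy]tri(propan-2-yl)silane | CC(C)[Si](Oc1cc(OCc2ccccc2)cc(OCc2ccccc2)c1)(C(C)C)C(C)C | intermediate
6 | {2,6-bis(benzyloxy)-4-[tri(propan-2-yl)silyloxy]phenyl}lithium | [Li]c1c(OCc2ccccc2)cc(O[Si](C(C)C)(C(C)C)C(C)C)cc1OCc1ccccc1 | intermediate (not isolated)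
7 | {2,6-bis(benzyloxy)-4-[tri(propan-2-yl)silyloxy]phenyl}magnesium bromide | Br[Mg]c1c(OCc2ccccc2)cc(O[Si](C(C)C)(C(C)C)C(C)C)cc1OCc1ccccc1 | intermediate (not isolated)
8 | (R)-N-[(1R)-1-{2,6-bis(benzyloxy)-4-[tri(propan-2-yl)silyloxy]phenyl}-5-chloropentyl]-2-methylpropane-2-sulfinamide | CC(C)(C)[S@@](=O)N[C@H](CCCCCl)c1c(OCc2ccccc2)cc(O[Si](C(C)C)(C(C)C)C(C)C)cc1OCc1ccccc1 | intermediate (not isolated)
9 | (2R)-2-{2,6-bis(benzyloxy)-4-[tri(propan-2-yl)silyloxy]phenyl}-1-[(R)-tert-butylsulfinyl]piperidine | CC(C)(C)[S@@](=O)N1CCCC[C@@H]1c1c(OCc2ccccc2)cc(O[Si](C(C)C)(C(C)C)C(C)C)cc1OCc1ccccc1 | intermediate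
10 | (2R)-2-{2,6-bis(benzyloxy)-4-[tri(propan-2-yl)silyloxy]phenyl}piperidine | N1CCCC[C@@H]1c1c(OCc2ccccc2)cc(O[Si](C(C)C)(C(C)C)C(C)C)cc1OCc1ccccc1 | intermediate (not isolated)
11 | (2R)-2-{2,6-bis(benzyloxy)-4-[tri(propan-2-yl)silyloxy]phenyl}-1-methylpiperidine | CN1CCCC[C@@H]1c1c(OCc2ccccc2)cc(O[Si](C(C)C)(C(C)C)C(C)C)cc1OCc1ccccc1 | intermediate
12 | 3,5-bis(benzyloxy)-4-[(2R)-1-methylpiperidin-2-yl]phenol | CN1CCCC[C@@H]1c1c(OCc2ccccc2)cc(O)cc1OCc1ccccc1 | intermediate
13 | 2,4-bis(benzyloxy)-6-hydroxy-3-[(2R)-1-methylpiperidin-2-yl]benzaldehyde | CN1CCCC[C@@H]1c1c(OCc2ccccc2)cc(O)c(C=O)c1OCc1ccccc1 | intermediate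
14 | 2-[dimethyl(oxo)-λ6-sulfanylidene]-1-phenylethan-1-one (dimethylsulfoxonium benzoylmethylide) | CS(C)(=O)=CC(=O)c1ccccc1 | starting material
15 | 1-{2,4-bis(benzyloxy)-6-hydroxy-3-[(2R)-1-methylpiperidin-2-yl]phenyl}-3-phenylpropane-1,3-dione | CN1CCCC[C@@H]1c1c(OCc2ccccc2)cc(O)c(C(=O)CC(=O)c2ccccc2)c1OCc1ccccc1 | intermediate (not isolated)
16 | 5,7-bis(benzyloxy)-6-[(2R)-1-methylpiperidin-2-yl]-2-phenyl-4H-chromen-4-one | CN1CCCC[C@@H]1c1c(OCc2ccccc2)cc2oc(-c3ccccc3)cc(=O)c2c1OCc1ccccc1 | intermediate
17 | (2S)-5,7-bis(benzyloxy)-4-{[diethoxy(methyl)silyl]oxy}-6-[(2R)-1-methylpiperidin-2-yl]-2-phenyl-2H-chromene | CN1CCCC[C@@H]1c1c(OCc2ccccc2)cc2c(c1OCc1ccccc1)C(O[Si](C)(OCC)OCC)=C[C@@H](c1ccccc1)O2 | intermediate (not isolated)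
18 | (2S)-5,7-bis(benzyloxy)-6-[(2R)-1-methylpiperidin-2-yl]-2-phenyl-2,3-dihydro-4H-chromen-4-one | CN1CCCC[C@@H]1c1c(OCc2ccccc2)cc2c(c1OCc1ccccc1)C(=O)C[C@@H](c1ccccc1)O2 | intermediate
19 | (2S)-5,7-dihydroxy-6-[(2R)-1-methylpiperidin-2-yl]-2-phenyl-2,3-dihydro-4H-chromen-4-one | CN1CCCC[C@@H]1c1c(O)cc2c(c1O)C(=O)C[C@@H](c1ccccc1)O2 | target

Total step count: 9. Longest linear sequence: 8 steps (from 4 through steps 2 to 9); step 1 is a one-step side branch that joins in step 3.

Steps most likely to fail

1. Step 8. Hydride delivery to the oxygen-bearing, aryl-substituted C2 may be slow, may discriminate the two faces poorly, or may be held up by binding of the basic amine to copper. The fallback sets out from 16 and hydrogenates it under a chiral ruthenium N-heterocyclic carbene catalyst (Ru(cod)(2-methylallyl)2, SINpEt·HBF4 of the handedness that leads to the 2S series, KOt-Bu, H2, toluene). This should saturate C2=C3 enantioselectively and then reduce the ketone, giving (2S,4S)-5,7-bis(benzyloxy)-6-[(2R)-1-methylpiperidin-2-yl]-2-phenyl-3,4-dihydro-2H-chromen-4-ol F1. Oxidation of the carbinol with Dess–Martin periodinane removes the C4 centre and comes back to the route at 18.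

2. Step 7. Cleavage of the aldehyde C–H at the doubly ortho-substituted carbonyl may be slow, the carbene may insert into the phenol O–H, or the amine may sequester rhodium. The fallback sets out from 13 and builds the two bonds one after the other. Excess lithium phenylacetylide (THF, −78 °C → rt) adds to the aldehyde and forms C3–C4, giving 1-{2,4-bis(benzyloxy)-6-hydroxy-3-[(2R)-1-methylpiperidin-2-yl]phenyl}-3-phenylprop-2-yn-1-ol F2 as a mixture of carbinol epimers. MnO2 (CH2Cl2, rt) oxidises it to 1-{2,4-bis(benzyloxy)-6-hydroxy-3-[(2R)-1-methylpiperidin-2-yl]phenyl}-3-phenylprop-2-yn-1-one F3. The phenoxide then closes ring C by 6-endo-dig conjugate addition (K2CO3, acetone, reflux), forming O1–C2 and coming back to the route at 16.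

3. Step 3. The basic aryl metal may deprotonate the enolisable aldimine instead of adding to it, and ether carried over from the metalation may loosen the magnesium chelate and erode facial control. The fallback sets out from 5 and uses the same aryllithium 6, which is acylated by tert-butyl 2-oxopiperidine-1-carboxylate (THF, −78 °C) to give tert-butyl N-(5-{2,6-bis(benzyloxy)-4-[tri(propan-2-yl)silyloxy]phenyl}-5-oxopentyl)carbamate F4. CF3CO2H (CH2Cl2, rt) removes the carbamate and the amino ketone condenses to 6-{2,6-bis(benzyloxy)-4-[tri(propan-2-yl)silyloxy]phenyl}-2,3,4,5-tetrahydropyridine F5. Asymmetric transfer hydrogenation of this cyclic imine (RuCl(p-cymene)[(S,S)-TsDPEN] or its antipode, whichever furnishes the (R)-amine, HCO2H/Et3N) sets the piperidine centre by catalyst control and comes back to the route at 10, which enters step 4 at the methylation.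

Further compounds
F1 | step 8 | (2S,4S)-5,7-bis(benzyloxy)-6-[(2R)-1-methylpiperidin-2-yl]-2-phenyl-3,4-dihydro-2H-chromen-4-ol | CN1CCCC[C@@H]1c1c(OCc2ccccc2)cc2c(c1OCc1ccccc1)[C@@H](O)C[C@@H](c1ccccc1)O2
F2 | step 7 | 1-{2,4-bis(benzyloxy)-6-hydroxy-3-[(2R)-1-methylpiperidin-2-yl]phenyl}-3-phenylprop-2-yn-1-ol (both carbinol epimers) | CN1CCCC[C@@H]1c1c(OCc2ccccc2)cc(O)c(C(O)C#Cc2ccccc2)c1OCc1ccccc1
F3 | step 7 | 1-{2,4-bis(benzyloxy)-6-hydroxy-3-[(2R)-1-methylpiperidin-2-yl]phenyl}-3-phenylprop-2-yn-1-one | CN1CCCC[C@@H]1c1c(OCc2ccccc2)cc(O)c(C(=O)C#Cc2ccccc2)c1OCc1ccccc1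
F4 | step 3 | tert-butyl N-(5-{2,6-bis(benzyloxy)-4-[tri(propan-2-yl)silyloxy]phenyl}-5-oxopentyl)carbamate | CC(C)(C)OC(=O)NCCCCC(=O)c1c(OCc2ccccc2)cc(O[Si](C(C)C)(C(C)C)C(C)C)cc1OCc1ccccc1
F5 | step 3 | 6-{2,6-bis(benzyloxy)-4-[tri(propan-2-yl)silyloxy]phenyl}-2,3,4,5-tetrahydropyridine | C1CCN=C(C1)c1c(OCc2ccccc2)cc(O[Si](C(C)C)(C(C)C)C(C)C)cc1OCc1ccccc1
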